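**Retrosynthetic overview**

1. Target 9 ⇐ open 2-aryl-1,3-diketone 6 by sugar hydrolysis, O1–C2 cyclodehydration and O-debenzylation. The furan is the only ring made and is formed last (C3–C3a first, then O1–C2).
2. Key disconnection C3–C3a: ring carbon C3' of a phloretin unit and C2 of a 1,3-diketone are both nucleophilic by nature. They are joined by using the diketone as its 2-chloro derivative 5, an enolonium (a2) equivalent.
3. Phloretin unit = naringin dihydrochalcone 4. The dihydrochalcone ketone is already in place and the 4'-OH is blocked by the natural neohesperidoside, so only the OH ortho to the acyl group can close the furan.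
4. Diketone 3 ⇐ crossed Claisen condensation of ketone 1 and ester 2. Benzyl ethers are used so that the resorcinol 2-OH can be freed before ring closure and direct it by hydrogen bonding.

Assumption: the target has no stereocentre, so there is no enantiomer to select; the only stereocentres on the way are those of the bought sugar unit (cleaved in step 3) and labile CH centres that are lost on aromatisation. Compounds 1, 2 and 4 are taken as catalogue materials (4 is the sweetener made from citrus naringin).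

**Step 1**
Reactants: 1 1-[2,4-bis(benzyloxy)phenyl]ethanone; 2 methyl 4-(benzyloxy)benzoate
Product: 3 1-[2,4-bis(benzyloxy)phenyl]-3-[4-(benzyloxy)phenyl]propane-1,3-dione
Conditions: NaH (2.5 equiv), THF, 65 °C; aq. HCl work-up
Reagents that add atoms: none
Why: Crossed Claisen condensation in which the sodium enolate of methyl ketone 1 is acylated by the non-enolisable aryl ester 2, driven by formation of the stabilised β-diketonate; no stereocentre is formed.

**Step 2**
Reactants: 3 1-[2,4-bis(benzyloxy)phenyl]-3-[4-(benzyloxy)phenyl]propane-1,3-dione; 4 naringin dihydrochalcone (1-[2,6-dihydroxy-4-(2-O-α-L-rhamnopyranosyl-β-D-glucopyranosyloxy)phenyl]-3-(4-hydroxyphenyl)propan-1-one)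
Product: 6 2-{2,4-dihydroxy-3-[3-(4-hydroxyphenyl)propanoyl]-6-(2-O-α-L-rhamnopyranosyl-β-D-glucopyranosyloxy)phenyl}-1-[2,4-bis(benzyloxy)phenyl]-3-[4-(benzyloxy)phenyl]propane-1,3-dione (epimeric at the new CH), via 2-chloro-1,3-dione 5 (not isolated)
Conditions: NCS (1.0 equiv), THF, rt; then 4 (1.2 equiv), NaHCO3 (3 equiv), THF/MeOH/H2O, 40 °C; AcOH to pH 6, crude product used directly (no silica, no strong acid)
Reagents that add atoms: none
Why: Proposed new method: NCS chlorinates the enolised β-diketone at C2 to give an α-chloro-β-diketone (enolonium equivalent), and the bicarbonate-generated ortho-phenolate of 4, which reacts at carbon in protic medium (C3' and C5' are equivalent and the 4'-oxygen carries the sugar), displaces chloride by SN2, so the two naturally nucleophilic carbons are joined; the closest known reaction type is the Feist–Benary-type C-alkylation of resorcinol/phloroglucinol-type phenols and cyclic 1,3-diones by α-chloro-β-dicarbonyl compounds; the new CH centre is formed without control and is destroyed in step 3.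

**Step 3**
Reactants: 6 C-alkylated triketone glycoside from step 2
Product: 9 1-[3-(2,4-dihydroxybenzoyl)-4,6-dihydroxy-2-(4-hydroxyphenyl)-1-benzofuran-7-yl]-3-(4-hydroxyphenyl)propan-1-one, via debenzylated triketone glycoside 7 (not isolated), via benzofuran neohesperidoside 8 (not isolated)
Conditions: H2 (1 atm), 10% Pd/C, THF/MeOH, rt; filter; then 2 M HCl, dioxane/H2O, 80 °C
Reagents that add atoms: none
Why: Hydrogenolysis of the three aryl benzyl ethers frees the resorcinol 2-OH, whose hydrogen bond deactivates its own carbonyl, so the acid-catalysed cyclodehydration (furan-forming half of the Feist–Benary-type synthesis) takes place by attack of the only adjacent free phenol (2'-OH, the 4'-oxygen still glycosylated) on the 4-hydroxybenzoyl carbonyl, and continued heating hydrolyses the aryl neohesperidoside (acetal hydrolysis); the labile CH centre vanishes on aromatisation and the target is achiral.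

**Compound list**

1 | 1-[2,4-bis(benzyloxy)phenyl]ethanone | CC(=O)c1ccc(OCc2ccccc2)cc1OCc1ccccc1 | starting material
2 | methyl 4-(benzyloxy)benzoate | COC(=O)c1ccc(OCc2ccccc2)cc1 | starting material
3 | 1-[2,4-bis(benzyloxy)phenyl]-3-[4-(benzyloxy)phenyl]propane-1,3-dione | O=C(CC(=O)c1ccc(OCc2ccccc2)cc1)c1ccc(OCc2ccccc2)cc1OCc1ccccc1 | intermediate
4 | naringin dihydrochalcone, 1-[2,6-dihydroxy-4-(2-O-α-L-rhamnopyranosyl-β-D-glucopyranosyloxy)phenyl]-3-(4-hydroxyphenyl)propan-1-one | OC[C@H]1O[C@@H](Oc2cc(O)c(C(=O)CCc3ccc(O)cc3)c(O)c2)[C@H](O[C@@H]4O[C@@H](C)[C@H](O)[C@@H](O)[C@H]4O)[C@@H](O)[C@@H]1O | starting material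
5 | 1-[2,4-bis(benzyloxy)phenyl]-3-[4-(benzyloxy)phenyl]-2-chloropropane-1,3-dione (racemic, labile CHCl) | O=C(C(Cl)C(=O)c1ccc(OCc2ccccc2)cc1)c1ccc(OCc2ccccc2)cc1OCc1ccccc1 | intermediate
6 | 2-{2,4-dihydroxy-3-[3-(4-hydroxyphenyl)propanoyl]-6-(2-O-α-L-rhamnopyranosyl-β-D-glucopyranosyloxy)phenyl}-1-[2,4-bis(benzyloxy)phenyl]-3-[4-(benzyloxy)phenyl]propane-1,3-dione (mixture of epimers at the dione C2) | OC[C@H]1O[C@@H](Oc2cc(O)c(C(=O)CCc3ccc(O)cc3)c(O)c2C(C(=O)c5ccc(OCc6ccccc6)cc5)C(=O)c7ccc(OCc8ccccc8)cc7OCc9ccccc9)[C@H](O[C@@H]4O[C@@H](C)[C@H](O)[C@@H](O)[C@H]4O)[C@@H](O)[C@@H]1O | intermediate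
7 | 2-{2,4-dihydroxy-3-[3-(4-hydroxyphenyl)propanoyl]-6-(2-O-α-L-rhamnopyranosyl-β-D-glucopyranosyloxy)phenyl}-1-(2,4-dihydroxyphenyl)-3-(4-hydroxyphenyl)propane-1,3-dione (mixture of epimers at the dione C2) | OC[C@H]1O[C@@H](Oc2cc(O)c(C(=O)CCc3ccc(O)cc3)c(O)c2C(C(=O)c5ccc(O)cc5)C(=O)c6ccc(O)cc6O)[C@H](O[C@@H]4O[C@@H](C)[C@H](O)[C@@H](O)[C@H]4O)[C@@H](O)[C@@H]1O | intermediate
8 | 1-[3-(2,4-dihydroxybenzoyl)-6-hydroxy-2-(4-hydroxyphenyl)-4-(2-O-α-L-rhamnopyranosyl-β-D-glucopyranosyloxy)-1-benzofuran-7-yl]-3-(4-hydroxyphenyl)propan-1-one | OC[C@H]1O[C@@H](Oc2cc(O)c(C(=O)CCc3ccc(O)cc3)c3oc(-c5ccc(O)cc5)c(C(=O)c6ccc(O)cc6O)c23)[C@H](O[C@@H]4O[C@@H](C)[C@H](O)[C@@H](O)[C@H]4O)[C@@H](O)[C@@H]1O | intermediate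
9 | 1-[3-(2,4-dihydroxybenzoyl)-4,6-dihydroxy-2-(4-hydroxyphenyl)-1-benzofuran-7-yl]-3-(4-hydroxyphenyl)propan-1-one (achiral) | O=C(CCc1ccc(O)cc1)c1c(O)cc(O)c2c(C(=O)c3ccc(O)cc3O)c(-c3ccc(O)cc3)oc12 | target

**Step count and risks**

Total steps: 3. Longest linear sequence: 3 (1/2 → 3 → 6 → 9).

Steps most likely to fail:

1. Step 2 (most at risk). The SN2 reaction joins a ring carbon flanked by two oxygens to a carbon flanked by two aroyl groups. O-alkylation, chlorine transfer to the phenol, or retro-Claisen cleavage of 5 by the phenolate may win. Fallback: reverse the polarity on the other partner. Set out from 4 and iodinate with N-iodosuccinimide (1.0 equiv, MeOH, 0 °C) at the equivalent C3'/C5' position to give 3'-iodonaringin dihydrochalcone F1. Then couple F1 with the enolate of diketone 3 under copper catalysis (CuI, L-proline, K2CO3, DMSO, 60 °C; Hurtley/Ullmann-type C-arylation of a β-diketone by an ortho-halophenol). This comes back to the route at 6.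

2. Step 3. Hot mineral acid, needed to hydrolyse the neohesperidoside, may degrade the polyphenolic product or leave the cleavage incomplete. Fallback: set out from 6, run the hydrogenolysis and only a mild acid closure (cat. TsOH, THF, rt) so that 8 is isolated, then remove the sugar enzymatically with naringinase (α-L-rhamnosidase/β-D-glucosidase, pH 4 acetate buffer, 50 °C). The enzyme first takes off rhamnose to give the target 4-O-β-D-glucopyranoside F2 and then glucose, coming back at 9.

3. Step 1. The ortho-benzyloxy ketone is hindered, and self-condensation or incomplete acylation may lower the yield. Fallback: set out from 1 and condense it with 4-(benzyloxy)benzaldehyde (O=Cc1ccc(OCc2ccccc2)cc1; KOH, EtOH, rt; Claisen–Schmidt) to give (E)-1-[2,4-bis(benzyloxy)phenyl]-3-[4-(benzyloxy)phenyl]prop-2-en-1-one F3. Epoxidise with H2O2/NaOH (MeOH/THF, 0 °C; Weitz–Scheffer) to the (±)-trans-epoxy ketone F4. Isomerise the α,β-epoxy ketone to the β-diketone with Pd(PPh3)4/dppe in toluene at 100 °C, coming back at 3.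

**Further compounds**

F1 | step 2 | 1-[2,6-dihydroxy-3-iodo-4-(2-O-α-L-rhamnopyranosyl-β-D-glucopyranosyloxy)phenyl]-3-(4-hydroxyphenyl)propan-1-one | OC[C@H]1O[C@@H](Oc2cc(O)c(C(=O)CCc3ccc(O)cc3)c(O)c2I)[C@H](O[C@@H]4O[C@@H](C)[C@H](O)[C@@H](O)[C@H]4O)[C@@H](O)[C@@H]1O
F2 | step 3 | 1-[3-(2,4-dihydroxybenzoyl)-4-(β-D-glucopyranosyloxy)-6-hydroxy-2-(4-hydroxyphenyl)-1-benzofuran-7-yl]-3-(4-hydroxyphenyl)propan-1-one | OC[C@H]1O[C@@H](Oc2cc(O)c(C(=O)CCc3ccc(O)cc3)c3oc(-c5ccc(O)cc5)c(C(=O)c6ccc(O)cc6O)c23)[C@H](O)[C@@H](O)[C@@H]1O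
F3 | step 1 | (E)-1-[2,4-bis(benzyloxy)phenyl]-3-[4-(benzyloxy)phenyl]prop-2-en-1-one | O=C(/C=C/c1ccc(OCc2ccccc2)cc1)c1ccc(OCc2ccccc2)cc1OCc1ccccc1
F4 | step 1 | (±)-trans-[2,4-bis(benzyloxy)phenyl]{3-[4-(benzyloxy)phenyl]oxiran-2-yl}methanone (racemate, one enantiomer drawn) | O=C([C@@H]1O[C@H]1c1ccc(OCc2ccccc2)cc1)c1ccc(OCc2ccccc2)cc1OCc1ccccc1
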